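The runs stem from a simulated flask for substances that don't exist, and the scatter is random.

Rings form slowly in the earlier runs, and at much the same pace in both: after 30.0 min violet holds 1.4% and red 1.9%, although violet was charged with 3.00 times the second end groups of red. Links, by contrast, follow that charge.

| flask | first end groups | second end groups | remark | time |
|---|---|---|---|---|
| violet | 6 mM | 1.5 equiv | run made earlier |  |
| red | 6 mM | 0.50 equiv | run made earlier |  |
| delta | 6.0 mM | 1.00 equiv |  | 4.0 h |
| zeta | 20 mM | 1.00 equiv |  | 4.0 h |
| beta | 60 mM | 1.00 equiv |  | 4.0 h |
| epsilon | 200 mM | 1.00 equiv |  | 4.0 h |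
| gamma | 500 mM | 1.00 equiv |  | 4.0 h |

| run | time / min | links / % | rings / % |
|---|---|---|---|
| violet | 15.0 | 10.9 | 1.3 |
| violet | 30.0 | 17.9 | 1.4 |
| violet | 50.0 | 23.7 | 1.9 |
| violet | 60.0 | 25.1 | 2.8 |
| violet | 80.0 | 28.5 | 3.3 |
| red | 15.0 | 3.9 | 0.7 |
| red | 30.0 | 5.8 | 1.9 |
| red | 50.0 | 7.6 | 2.9 |
| red | 60.0 | 9.8 | 3.5 |
| red | 80.0 | 9.5 | 3.8 |

(each reading ± 0.3 percentage points)

- "hardly changes" means that all values lie within two and a half points (for a concentration: within two and a half percent of the largest)

* share of links in all that became links or rings for delta, zeta, beta, epsilon, gamma, in this order
* the course of these numbers from the first flask to the last (falls, then rises / hardly changes / falls all the way / rises all the way / rises, then falls)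

The mean of those ring readings gives a ring constant of 5.50 × 10⁻⁴ min⁻¹, and the first link readings, taken per mM of second end groups charged, give a link constant of 0.0140 L mol⁻¹ s⁻¹. If links grow with c(first end groups) times c(second end groups) and rings with c(first end groups), then c(first end groups) cancels from the comparison of the two rates. The quotient of the constants, S = 1.52 mM⁻¹, is a selectivity factor: links made per ring for each mM of second end groups standing in the flask at that moment.

At the start of delta this gives 9.13 links per ring, a share of 90.1%. The objection is that second end groups do not stay. Violet gains 10.9% of links in its first 15.0 min but 3.4 percentage points in its last 20.0 min, though links have used 1.71 mM of the 9.00 mM charged. So second end groups appear to leave by another way. Allowing for the first end groups used, that fall reads as a decay time of 58.4 min. Over 4.0 h the average c(second end groups) in delta is then reckoned at 1.46 mM, which lowers the reckoned share to 68.9%.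

A further objection concerns gamma. There, at the charged concentration, links consume second end groups faster than the decay does, whereas in delta they consume them more slowly than the decay does. Letting both end groups fall together in gamma gives a share of 99.4%, in a reckoning that leaves the decay out. The reckoning therefore commits to a share that rises from flask to flask between these two values.

The forecast reads 77%, 88%, 94%, 97%, 98.5%, course rises all the way, on the ground that “the link-to-ring competition scales with concentration”.

The flasks give 73.7%, 88.2%, 94.5%, 97.7%, 98.8%, course rises all the way.

    first end groups + second end groups → rings, rate k1*[first end groups] as long as [second end groups] is above zero (k = 9.10 × 10⁻⁶ s⁻¹)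
    second end groups ⇌ dormant form (K = 2.60, k = 2.50 × 10⁻⁴ s⁻¹)
    second end groups → decomposed reagent (k = 7.20 × 10⁻⁵ s⁻¹)
    first end groups + second end groups → links (k = 0.0170 L mol⁻¹ s⁻¹)

In delta, first end groups go to links over rings at a rate ratio of 11 at the start, 8.0 at 0.220 h and 0.84 at 4.00 h, where c(second end groups) stands at 0.447 mM and S times that is 0.681. In zeta, between 2.00 h and 4.00 h, links gain 5.5 points and rings 2.9 points, a ratio of 1.88, and S times the mean c(second end groups) of those two moments is 1.63.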